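**Assumption (one line):** the 2'-OH chalcone stays open-chain under the basic condensation (the 6'-OBn group disfavours spontaneous cyclisation), and the quinine- or quinidine-derived catalyst that delivers the (2S) isomer is chosen by a small screen.

## Retrosynthetic overview
- Disconnect the pyranone C2–O bond (intramolecular oxa-Michael) to a 2'-hydroxychalcone, then the chalcone C=C (Claisen–Schmidt) to an A-ring acetophenone and a B-ring aldehyde of similar size.
- The A-ring acetophenone comes from resorcinol by C–H borylation, oxidation to a 1,3,5-trioxygenated arene, then ortho-acetylation.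
- The B-ring aldehyde comes from catechol by two directed ortho-lithiation/prenylations, then para-formylation of the symmetric diprenyl catechol.
- Both aromatic rings are made first. Ring C is closed last in the stereodefining cyclisation, followed by one global deprotection.

## Route

**Step 1**
Reactants: 1 resorcinol
Product: 2 1,3-bis(benzyloxy)benzene
Conditions: BnBr, K2CO3, DMF, 60 °C
Reagents that add atoms: benzyl bromide, BrCc1ccccc1
Why: Williamson bis-O-alkylation protects both phenols with groups that survive the later Lewis-acid, base and organolithium steps.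

**Step 2**
Reactants: 2
Product: 3 2-[3,5-bis(benzyloxy)phenyl]-4,4,5,5-tetramethyl-1,3,2-dioxaborolane
Conditions: B2pin2, [Ir(cod)OMe]2 (1.5 mol%), dtbpy (3 mol%), THF, 80 °C
Reagents that add atoms: bis(pinacolato)diboron, CC1(C)OB(OC1(C)C)B2OC(C)(C)C(C)(C)O2
Why: Ir-catalysed C–H borylation is sterically controlled, so 1,3-disubstituted arenes borylate at the only position not flanked by a substituent (C5).

**Step 3**
Reactants: 3
Product: 4 3,5-bis(benzyloxy)phenol
Conditions: 30% H2O2, 1 M NaOH, THF, 0 °C → rt
Reagents that add atoms: hydrogen peroxide, OO (supplies the phenol oxygen)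
Why: oxidative deborylation of the arylboronate (1,2-aryl shift from boron to oxygen) gives the 1,3,5-trioxygenated arene.

**Step 4**
Reactants: 4
Product: 5 1-[4,6-bis(benzyloxy)-2-hydroxyphenyl]ethan-1-one
Conditions: AcOH, BF3·OEt2, 60 °C
Reagents that add atoms: acetic acid, CC(=O)O (supplies the acetyl group)
Why: BF3-promoted Friedel–Crafts (Hoesch/Fries-type) acylation of the very electron-rich phenol occurs ortho to OH, the position most activated and least hindered, giving the chelated 2'-hydroxyacetophenone.

**Step 5**
Reactants: 6 catechol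
Product: 7 1,2-bis(methoxymethoxy)benzene
Conditions: NaH, THF, 0 °C; then MOMCl, rt
Reagents that add atoms: chloromethyl methyl ether, COCCl
Why: bis-MOM protection masks the catechol and installs a strong ortho-directing group for lithiation.

**Step 6**
Reactants: 7
Product: 8 1,2-bis(methoxymethoxy)-3-(3-methylbut-2-en-1-yl)benzene
Conditions: n-BuLi, TMEDA, THF, 0 °C; then prenyl bromide, −78 °C → rt
Reagents that add atoms: prenyl bromide, CC(C)=CCBr
Why: directed ortho-metalation (MOM coordination) gives the 3-lithioarene, which undergoes SN2 alkylation with the allylic bromide.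

**Step 7**
Reactants: 8
Product: 9 2,3-bis(methoxymethoxy)-1,4-bis(3-methylbut-2-en-1-yl)benzene
Conditions: s-BuLi, TMEDA, THF, −78 °C; then prenyl bromide, −78 °C → rt
Reagents that add atoms: prenyl bromide, CC(C)=CCBr
Why: the second directed ortho-metalation occurs at the remaining position ortho to the other OMOM, at low temperature to avoid prenylic deprotonation, giving the symmetric 3,6-diprenylcatechol bis-ether.

**Step 8**
Reactants: 9
Product: 10 3,4-bis(methoxymethoxy)-2,5-bis(3-methylbut-2-en-1-yl)benzaldehyde
Conditions: Cl2CHOMe, TiCl4, CH2Cl2, −78 → 0 °C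
Reagents that add atoms: dichloromethyl methyl ether, COC(Cl)Cl (CHO carbon); water on work-up (O)
Why: Rieche formylation goes para to an OMOM and ortho to a prenyl; the two free positions of 9 are equivalent by symmetry, so a single regioisomer forms, and this places CHO para to the future C4'–O as required.

**Step 9**
Reactants: 5 + 10
Product: 11 (E)-2'-hydroxychalcone: (E)-1-[4,6-bis(benzyloxy)-2-hydroxyphenyl]-3-[3,4-bis(methoxymethoxy)-2,5-bis(3-methylbut-2-en-1-yl)phenyl]prop-2-en-1-one
Conditions: 50% aq. KOH, EtOH, rt, 48 h; quench AcOH
Reagents that add atoms: none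
Why: Claisen–Schmidt aldol condensation joins the A and B fragments; dehydration gives the conjugated E-enone, and the MOM, benzyl and prenyl groups are base-stable.

**Step 10**
Reactants: 11
Product: 12 (2S)-5,7-bis(benzyloxy)-3',4'-bis(methoxymethoxy)-2',5'-diprenylflavanone
Conditions: cinchona-derived bifunctional squaramide or thiourea catalyst (10 mol%), toluene, 25 °C, 72 h
Reagents that add atoms: none
Why: catalytic asymmetric intramolecular oxa-Michael (6-endo-trig) — the tertiary amine deprotonates the 2'-OH and the H-bond donor activates the enone, so the phenoxide attacks one enantiotopic face of the β-carbon and sets C2 as (S).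

**Step 11**
Reactants: 12
Product: 13 sigmoidin A
Conditions: BCl3, pentamethylbenzene, CH2Cl2, −78 → −20 °C; quench MeOH, cold aq. NaHCO3
Reagents that add atoms: none
Why: BCl3 cleaves both benzyl ethers and both MOM ethers in one operation, with no hydrogenolysis so the prenyl alkenes survive; the pentamethylbenzene scavenges benzyl cations, and the non-epimerising cold acidic conditions leave C2 untouched.

## Compound list
1 | resorcinol | Oc1cccc(O)c1 | starting material
2 | 1,3-bis(benzyloxy)benzene | c1ccc(COc2cccc(OCc3ccccc3)c2)cc1 | intermediate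
3 | 2-[3,5-bis(benzyloxy)phenyl]-4,4,5,5-tetramethyl-1,3,2-dioxaborolane | CC1(C)OB(OC1(C)C)c1cc(OCc2ccccc2)cc(OCc2ccccc2)c1 | intermediate
4 | 3,5-bis(benzyloxy)phenol | Oc1cc(OCc2ccccc2)cc(OCc2ccccc2)c1 | intermediate
5 | 1-[4,6-bis(benzyloxy)-2-hydroxyphenyl]ethan-1-one | CC(=O)c1c(O)cc(OCc2ccccc2)cc1OCc1ccccc1 | intermediate
6 | catechol | Oc1ccccc1O | starting material
7 | 1,2-bis(methoxymethoxy)benzene | COCOc1ccccc1OCOC | intermediate
8 | 1,2-bis(methoxymethoxy)-3-prenylbenzene | COCOc1cccc(CC=C(C)C)c1OCOC | intermediate
9 | 2,3-bis(methoxymethoxy)-1,4-diprenylbenzene | CC(C)=CCc1ccc(CC=C(C)C)c(OCOC)c1OCOC | intermediate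
10 | 3,4-bis(methoxymethoxy)-2,5-diprenylbenzaldehyde | CC(C)=CCc1cc(C=O)c(CC=C(C)C)c(OCOC)c1OCOC | intermediate
11 | (E)-2'-hydroxychalcone (A/B coupling product) | O=C(/C=C/c1cc(CC=C(C)C)c(OCOC)c(OCOC)c1CC=C(C)C)c1c(O)cc(OCc2ccccc2)cc1OCc1ccccc1 | intermediate
12 | (2S)-5,7-bis(benzyloxy)-3',4'-bis(MOM-oxy)-2',5'-diprenylflavanone | CC(C)=CCc1cc([C@@H]2CC(=O)c3c(OCc4ccccc4)cc(OCc4ccccc4)cc3O2)c(CC=C(C)C)c(OCOC)c1OCOC | intermediate
13 | sigmoidin A | CC(C)=CCc1cc([C@@H]2CC(=O)c3c(O)cc(O)cc3O2)c(CC=C(C)C)c(O)c1O | target

## Totals
- Total step count: 11.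
- Longest linear sequence: 7 (steps 1–4, 9, 10, 11; the other branch, steps 5–8 then 9–11, is also 7).

## Three steps most likely to fail
1. **Step 10 (enantioselective oxa-Michael):** the ortho-prenyl B-ring and the reversible cyclisation may erode ee. Fallback: cyclise 11 racemically (NaOAc, EtOH, reflux), resolve the protected flavanone 12 by preparative chiral-phase HPLC, and carry the (S)-enantiomer into step 11.
2. **Step 8 (Rieche formylation):** TiCl4 may cleave the MOM groups or cyclise a prenyl group. Fallback: brominate 9 (NBS, MeCN, −20 °C), then do Br–Li exchange (t-BuLi, −78 °C) and quench with DMF to give 10 without a strong Lewis acid.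
3. **Step 11 (global deprotection with BCl3):** acid may cyclise the ortho-prenyl phenols or open the flavanone. Fallback: re-route with the A-ring phenols as allyl ethers (allyl bromide in step 1), then remove MOM groups with PPTS in t-BuOH and the allyl groups with Pd(PPh3)4 and PhSiH3, avoiding strong Lewis acids.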